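**Retrosynthetic overview**
1. Numbering: coumarin O1, C2–C8a (benzo ring A); chroman O1', C2'–C8a' (benzo ring B); the halves meet at C3–C6'. The route rests on ring B. C8a' (oxygen), C4a' (the C4' methylene), C5' (methoxy) and C6' (coumarin C3) are four neighbouring substituted carbons beside two CH positions (C7', C8'), which is the substitution print of a vinylketene plus 1-alkoxyalkyne benzannulation.
2. Last ring: O1'–C2', by acid-catalysed addition of the C8a' phenol to an ortho-prenyl group, run together with removal of the 7-O-MOM group.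
3. Key disconnection: ring B is cut at C4a'–C8a', C5'–C6' and C8'–C8a'. This gives 1-methoxy-5-methylhex-4-en-1-yne (C4a', C5', prenyl) and coumarin-3-yl(vinyl)ketene (C6', C7', C8', C8a'). The ketene comes from the coumarin-3-yl alpha-diazo vinyl ketone by photochemical Wolff rearrangement, so the hindered C3–C6' bond exists before ring B does and needs no cross-coupling.
4. The diazo ketone goes back to the vinyl ketone (deacylative diazo transfer), then to the coumarin-3-acetic acid (acyl Stille coupling), then to a differentiated phloroglucinaldehyde and succinic anhydride (Perkin condensation, which closes the pyranone).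
5. Ring order: ring A bought, pyranone (step 3), ring B (step 7), dihydropyran (step 8).

Key step: step 7

Remark: the target has no stereocentre and the C3–C6' axis is taken as freely rotating. No stereocontrol is needed, and the two transient stereogenic carbons on the way form as racemates and vanish again.

**Step 1**
Reactants: 1 2,4,6-trihydroxybenzaldehyde
Product: 2 2,6-dihydroxy-4-(methoxymethoxy)benzaldehyde
Conditions: MOMCl (1.0 equiv), i-Pr2NEt (1.1 equiv), THF, 0 °C
Reagents that add atoms: chloromethyl methyl ether COCCl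
Why: Base-mediated O-alkylation (Williamson type): the 4-OH is the most acidic hydroxyl and the only one not tied to the formyl oxygen by a hydrogen bond, and the hard chloromethyl ether reacts at oxygen and not at the nucleophilic ring carbons, so one equivalent should stop at the 4-O-MOM ether.

**Step 2**
Reactants: 2 2,6-dihydroxy-4-(methoxymethoxy)benzaldehyde
Product: 3 2-hydroxy-6-methoxy-4-(methoxymethoxy)benzaldehyde
Conditions: MeI (1.05 equiv), K2CO3 (1.1 equiv), acetone, rt
Reagents that add atoms: iodomethane CI
Why: Williamson methylation of one of two equivalent hydroxyls; once one is methylated the survivor alone chelates the formyl oxygen and ionises less readily, so one equivalent of MeI and base should give the monoether.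

**Step 3**
Reactants: 3 2-hydroxy-6-methoxy-4-(methoxymethoxy)benzaldehyde; 4 succinic anhydride
Product: 5 [5-methoxy-7-(methoxymethoxy)-2-oxo-2H-chromen-3-yl]acetic acid
Conditions: 4 (3 equiv), anhydrous disodium succinate Na2C4H4O4 (1.5 equiv), melt, 150 °C, N2; aq NaHCO3, then citric acid to pH 4, 0 °C
Reagents that add atoms: none
Why: Perkin condensation in the variant long used for coumarin-3-acetic acids: the enolised anhydride adds to the aldehyde, the ortho hydroxyl lactonises onto the carbonyl next to the new C–C bond (six-membered pyranone) and beta-elimination of the other carboxylate arm sets C3=C4, while the carboxylate buffer keeps strong acid away from the MOM ether.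

**Step 4**
Reactants: 5 [5-methoxy-7-(methoxymethoxy)-2-oxo-2H-chromen-3-yl]acetic acid; 6 tributyl(vinyl)stannane
Product: 8 5-methoxy-7-(methoxymethoxy)-3-(2-oxobut-3-en-1-yl)-2H-chromen-2-one, via acid chloride 7 (not isolated)
Conditions: Me2C=C(Cl)NMe2 (1.1 equiv), CH2Cl2, 0 °C to rt; concentrate; 6 (1.1 equiv), Pd2(dba)3 (2.5 mol %), P(2-furyl)3 (10 mol %), BHT (trace), THF, rt to 45 °C; KF/silica filtration, product kept cold
Reagents that add atoms: 1-chloro-N,N,2-trimethylprop-1-en-1-amine CC(C)=C(Cl)N(C)C (supplies only the chlorine of 7; nothing of it stays in 8)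
Why: The alpha-chloroenamine makes the acid chloride without releasing HCl (MOM ether safe), and the Stille acylation (oxidative addition of the acyl chloride to zerovalent palladium, vinyl transfer from tin, reductive elimination) gives the vinyl ketone without a hard nucleophile or base that would attack the lactone, the acidic C3–CH2 or the new enone.

**Step 5**
Reactants: 8 5-methoxy-7-(methoxymethoxy)-3-(2-oxobut-3-en-1-yl)-2H-chromen-2-one
Product: 10 3-(1-diazo-2-oxobut-3-en-1-yl)-5-methoxy-7-(methoxymethoxy)-2H-chromen-2-one, via trifluoroacetyl diketone 9 (not isolated)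
Conditions: 8 added to LiN(SiMe3)2 (1.15 equiv), THF, −78 °C; CF3CO2CH2CF3 (1.3 equiv), −78 °C, 10 min; cold 0.5 M HCl wash, crude used; MsN3 (1.5 equiv), Et3N (1.5 equiv), H2O (1 equiv), MeCN, 0 to 20 °C, dark; NaHCO3 wash; stored at −20 °C in the dark and used promptly
Reagents that add atoms: methanesulfonyl azide CS(=O)(=O)N=[N+]=[N-] (the two diazo nitrogens of 10); 2,2,2-trifluoroethyl trifluoroacetate O=C(OCC(F)(F)F)C(F)(F)F (the trifluoroacetyl group of 9 only)
Why: Detrifluoroacetylative (deacylative Regitz) diazo transfer, the method made for base-sensitive alpha'-diazo enones: inverse addition to the amide at −78 °C converts the enone at once into the delocalised enolate of the doubly activated C3–CH2, C-trifluoroacetylation gives a 1,3-diketone acidic enough for Et3N, and from then on the acryloyl group belongs to an enolate or a diazo ketone and is a poor Michael acceptor.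

**Step 6**
Reactants: 11 chloroacetaldehyde dimethyl acetal; 12 1-bromo-3-methylbut-2-ene (prenyl bromide)
Product: 14 1-methoxy-5-methylhex-4-en-1-yne, via sodium methoxyacetylide 13 (not isolated)
Conditions: NaNH2 (3.0 equiv), liquid NH3, −33 °C; 12 (0.9 equiv) in Et2O, −45 to −33 °C; NH3 evaporated, pentane/cold water, distilled from K2CO3 under reduced pressure
Reagents that add atoms: sodium amide [Na+].[NH2-] (the sodium of 13 only)
Why: One-pot alkoxyacetylide synthesis and alkylation: three equivalents of amide remove methanol and HCl from the chloroacetal and deprotonate the methoxyacetylene, and the acetylide displaces bromide at the primary carbon of 12 (SN2, the tertiary terminus being too hindered for SN2'), with no amide left to isomerise the skipped enyne.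

**Step 7**
Reactants: 10 3-(1-diazo-2-oxobut-3-en-1-yl)-5-methoxy-7-(methoxymethoxy)-2H-chromen-2-one; 14 1-methoxy-5-methylhex-4-en-1-yne
Product: 19 3-[4-hydroxy-2-methoxy-3-(3-methylbut-2-en-1-yl)phenyl]-5-methoxy-7-(methoxymethoxy)-2H-chromen-2-one, via vinylketene 15 (not isolated), via vinylcyclobutenone 16 (not isolated), via dienylketene 17 (not isolated), via cyclohexadienone 18 (not isolated)
Conditions: 10 (0.05 M, CH2Cl2) added over 2 h to 14 (3 equiv) in CH2Cl2 under 440–450 nm LED light, 10–15 °C, N2; solvent and excess 14 evaporated at or below 25 °C; toluene, 100 °C, dark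
Reagents that add atoms: none
Why: Blue light should reach only the long-wavelength diazo band of 10, since the dialkoxycoumarin chromophore is expected to be transparent at 440 nm; N2 leaves and the vinyl group shifts from the acyl carbon to the former diazo carbon (Wolff rearrangement), giving ketene 15 with coumarin C3 already on the future C6'. The electrophilic ketene carbonyl carbon is attacked by the nucleophilic, prenyl-bearing alkyne carbon of 14 (beta to the methoxy oxygen), so the [2+2] cycloaddition forms C4a'–C8a' and C5'–C6' in one orientation and gives racemic 16, which should neither absorb at 440 nm nor open at 15 °C and therefore accumulates. In the dark at 100 °C a reversible, strain-driven conrotatory 4π opening gives dienylketene 17, ring B closes by disrotatory 6π electrocyclisation of the ketene carbon onto the vinyl CH2 (C8'–C8a'), and dienone 18 tautomerises to phenol 19, so the quaternary stereocentre of 16 is erased and none remains. This is the Danheiser benzannulation in its diazo ketone form, with visible-light Wolff rearrangement of alpha-aryl alpha-diazo ketones and the classical diarylketene–alkoxyacetylene adduct-to-naphthol rearrangement as the closest relatives. The selectivity needed is periselectivity in the 6π step, because the quaternary carbon of 16 bears two alkenyl groups: closure on the unsubstituted vinyl terminus should beat closure on coumarin C4, which is disubstituted, crowded by the peri 5-OMe and part of the cinnamate conjugation, and since the ring opening is reversible both dienylketene geometries drain through the faster channel. Separating a cold light stage from a hot dark stage also keeps phenol away while ketene 15 is being generated (no aryl ester formation), and a methyl ynol ether cannot fragment by retro-ene reaction.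

**Step 8**
Reactants: 19 3-[4-hydroxy-2-methoxy-3-(3-methylbut-2-en-1-yl)phenyl]-5-methoxy-7-(methoxymethoxy)-2H-chromen-2-one
Product: 21 7-hydroxy-5-methoxy-3-(5-methoxy-2,2-dimethyl-3,4-dihydro-2H-chromen-6-yl)-2H-chromen-2-one (CNP0139207.0), via free bisphenol 20 (not isolated)
Conditions: p-TsOH·H2O (0.3 equiv), MeOH, 50 °C; evaporate; ClCH2CH2Cl, 70 °C
Reagents that add atoms: none
Why: Acid-catalysed acetal exchange first removes the MOM group in methanol, where the formaldehyde unit leaves as dimethoxymethane and cannot alkylate the electron-rich rings, and in the non-nucleophilic solvent Markovnikov protonation of the prenyl alkene gives a tertiary cation that is captured by the only neighbouring hydroxyl, at C8a' (6-endo hydroalkoxylation to the 2,2-dimethylchroman, the other ortho oxygen being blocked as its methyl ether).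

**Compound list**
1 | 2,4,6-trihydroxybenzaldehyde | O=Cc1c(O)cc(O)cc1O | starting material
2 | 2,6-dihydroxy-4-(methoxymethoxy)benzaldehyde | O=Cc1c(O)cc(OCOC)cc1O | intermediate
3 | 2-hydroxy-6-methoxy-4-(methoxymethoxy)benzaldehyde | O=Cc1c(O)cc(OCOC)cc1OC | intermediate
4 | succinic anhydride | O=C1CCC(=O)O1 | starting material
5 | [5-methoxy-7-(methoxymethoxy)-2-oxo-2H-chromen-3-yl]acetic acid | OC(=O)Cc1cc2c(OC)cc(OCOC)cc2oc1=O | intermediate
6 | tributyl(vinyl)stannane | C=C[Sn](CCCC)(CCCC)CCCC | starting material
7 | [5-methoxy-7-(methoxymethoxy)-2-oxo-2H-chromen-3-yl]acetyl chloride | O=C(Cl)Cc1cc2c(OC)cc(OCOC)cc2oc1=O | intermediate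
8 | 5-methoxy-7-(methoxymethoxy)-3-(2-oxobut-3-en-1-yl)-2H-chromen-2-one | C=CC(=O)Cc1cc2c(OC)cc(OCOC)cc2oc1=O | intermediate
9 | 5-methoxy-7-(methoxymethoxy)-3-(1,1,1-trifluoro-2,4-dioxohex-5-en-3-yl)-2H-chromen-2-one (racemic, largely enolised) | C=CC(=O)C(C(=O)C(F)(F)F)c1cc2c(OC)cc(OCOC)cc2oc1=O | intermediate
10 | 3-(1-diazo-2-oxobut-3-en-1-yl)-5-methoxy-7-(methoxymethoxy)-2H-chromen-2-one | C=CC(=O)C(=[N+]=[N-])c1cc2c(OC)cc(OCOC)cc2oc1=O | intermediate
11 | chloroacetaldehyde dimethyl acetal | COC(CCl)OC | starting material
12 | 1-bromo-3-methylbut-2-ene | CC(C)=CCBr | starting material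
13 | sodium methoxyacetylide | [Na+].[C-]#COC | intermediate
14 | 1-methoxy-5-methylhex-4-en-1-yne | COC#CCC=C(C)C | intermediate
15 | 2-[5-methoxy-7-(methoxymethoxy)-2-oxo-2H-chromen-3-yl]buta-1,3-dien-1-one | C=CC(=C=O)c1cc2c(OC)cc(OCOC)cc2oc1=O | intermediate
16 | 3-[1-ethenyl-2-methoxy-3-(3-methylbut-2-en-1-yl)-4-oxocyclobut-2-en-1-yl]-5-methoxy-7-(methoxymethoxy)-2H-chromen-2-one (racemic) | O=C1C(CC=C(C)C)=C(OC)C1(C=C)c1cc2c(OC)cc(OCOC)cc2oc1=O | intermediate
17 | (3Z)-3-methoxy-4-[5-methoxy-7-(methoxymethoxy)-2-oxo-2H-chromen-3-yl]-2-(3-methylbut-2-en-1-yl)hexa-1,3,5-trien-1-one | O=C=C(CC=C(C)C)/C(OC)=C(\C=C)c1cc2c(OC)cc(OCOC)cc2oc1=O | intermediate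
18 | 3-methoxy-4-[5-methoxy-7-(methoxymethoxy)-2-oxo-2H-chromen-3-yl]-2-(3-methylbut-2-en-1-yl)cyclohexa-2,4-dien-1-one | O=C1CC=C(c2cc3c(OC)cc(OCOC)cc3oc2=O)C(OC)=C1CC=C(C)C | intermediate
19 | 3-[4-hydroxy-2-methoxy-3-(3-methylbut-2-en-1-yl)phenyl]-5-methoxy-7-(methoxymethoxy)-2H-chromen-2-one | COCOc1cc(OC)c2cc(-c3ccc(O)c(CC=C(C)C)c3OC)c(=O)oc2c1 | intermediate
20 | 7-hydroxy-3-[4-hydroxy-2-methoxy-3-(3-methylbut-2-en-1-yl)phenyl]-5-methoxy-2H-chromen-2-one | Oc1cc(OC)c2cc(-c3ccc(O)c(CC=C(C)C)c3OC)c(=O)oc2c1 | intermediate
21 | 7-hydroxy-5-methoxy-3-(5-methoxy-2,2-dimethyl-3,4-dihydro-2H-chromen-6-yl)-2H-chromen-2-one | COc1c(-c2cc3c(OC)cc(O)cc3oc2=O)ccc2c1CCC(C)(C)O2 | target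

**Step count**
Total steps: 8.
Longest linear sequence: 7 (steps 1, 2, 3, 4, 5, 7, 8). Step 6 is the side branch.

**Steps most likely to fail**

1. **Step 7.**
 - Risks: the alkenyl-diazo unit may cyclise thermally onto C4 before it is photolysed. The photogenerated carbene may be intercepted by the electron-rich alkyne before the 1,2-shift. The 6π closure may use the coumarin C3=C4 bond instead of the vinyl group.
 - Fallback: sets out from 3 and comes back at 21. Ring B is brought in ready-made and the C3–C6' bond comes from a classical 3-arylcoumarin condensation.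
 - 2,4-Dihydroxyacetophenone and 3-methylbut-2-enal are condensed in hot pyridine. This chromenylation of a mono-chelated resorcinol goes to the carbon between the two oxygens and gives 1-(5-hydroxy-2,2-dimethyl-2H-chromen-6-yl)ethan-1-one F1.
 - Hydrogenation (H2, Pd/C, EtOAc) gives 1-(5-hydroxy-2,2-dimethyl-3,4-dihydro-2H-chromen-6-yl)ethan-1-one F2.
 - Methylation (Me2SO4, K2CO3, acetone, reflux) gives 1-(5-methoxy-2,2-dimethyl-3,4-dihydro-2H-chromen-6-yl)ethan-1-one F3.
 - The Willgerodt–Kindler reaction (S8, morpholine, 130 °C) gives 2-(5-methoxy-2,2-dimethyl-3,4-dihydro-2H-chromen-6-yl)-1-(morpholin-4-yl)ethane-1-thione F4.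
 - Hydrolysis (KOH, aq EtOH, reflux) gives (5-methoxy-2,2-dimethyl-3,4-dihydro-2H-chromen-6-yl)acetic acid F5.
 - Perkin–Oglialoro condensation of F5 with 3 (Ac2O, Et3N, 110 °C) gives 5-methoxy-3-(5-methoxy-2,2-dimethyl-3,4-dihydro-2H-chromen-6-yl)-7-(methoxymethoxy)-2H-chromen-2-one F6.
 - p-TsOH in MeOH at 50 °C then releases 21.

2. **Step 5.**
 - Risks: anionic oligomerisation of the unsubstituted enone during enolisation, acylation on oxygen instead of carbon, and slow loss of the diazo ketone by cyclisation during the transfer.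
 - Fallback: sets out from 8 and comes back at 10. The enone is masked as a Mannich base while the diazo group is installed.
 - Me2NH (1 equiv, THF, 0 °C) adds to 8 to give 3-[4-(dimethylamino)-2-oxobutyl]-5-methoxy-7-(methoxymethoxy)-2H-chromen-2-one F7.
 - Direct Regitz transfer (4-acetamidobenzenesulfonyl azide, DBU, MeCN, 0 °C) at the benzylic-type CH2 gives 3-[1-diazo-4-(dimethylamino)-2-oxobutyl]-5-methoxy-7-(methoxymethoxy)-2H-chromen-2-one F8.
 - MeI gives the quaternary salt 4-diazo-4-[5-methoxy-7-(methoxymethoxy)-2-oxo-2H-chromen-3-yl]-N,N,N-trimethyl-3-oxobutan-1-aminium iodide F9.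
 - K2CO3 in CH2Cl2/H2O at rt then unmasks the vinyl group by beta-elimination. The known dehydrohalogenation of beta-halo diazo ketones is the analogous reaction.

3. **Step 3.**
 - Risks: loss of the MOM ether and charring in the hot melt, and sluggish addition to a hindered, chelated, electron-rich aldehyde.
 - Fallback: sets out from 3 and comes back at 5. The C3=C4 bond is made by olefination under neutral to basic conditions.
 - Methyl (triphenylphosphoranylidene)acetate (2 equiv) is alkylated with methyl bromoacetate (transylidation) to give dimethyl 2-(triphenylphosphoranylidene)butanedioate F10.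
 - Wittig reaction of F10 with 3 in refluxing toluene gives dimethyl (E)-2-[2-hydroxy-6-methoxy-4-(methoxymethoxy)benzylidene]butanedioate F11.
 - Heating in N,N-diethylaniline (thermal alkene equilibration and lactonisation) gives methyl [5-methoxy-7-(methoxymethoxy)-2-oxo-2H-chromen-3-yl]acetate F12.
 - LiOH in THF/H2O followed by acidification to pH 4 with citric acid, which recloses any opened lactone, gives 5.

**Further compounds**
F1 | step 7 | 1-(5-hydroxy-2,2-dimethyl-2H-chromen-6-yl)ethan-1-one | CC(=O)c1ccc2c(C=CC(C)(C)O2)c1O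
F2 | step 7 | 1-(5-hydroxy-2,2-dimethyl-3,4-dihydro-2H-chromen-6-yl)ethan-1-one | CC(=O)c1ccc2c(CCC(C)(C)O2)c1O
F3 | step 7 | 1-(5-methoxy-2,2-dimethyl-3,4-dihydro-2H-chromen-6-yl)ethan-1-one | CC(=O)c1ccc2c(CCC(C)(C)O2)c1OC
F4 | step 7 | 2-(5-methoxy-2,2-dimethyl-3,4-dihydro-2H-chromen-6-yl)-1-(morpholin-4-yl)ethane-1-thione | S=C(Cc1ccc2c(CCC(C)(C)O2)c1OC)N1CCOCC1
F5 | step 7 | (5-methoxy-2,2-dimethyl-3,4-dihydro-2H-chromen-6-yl)acetic acid | OC(=O)Cc1ccc2c(CCC(C)(C)O2)c1OC
F6 | step 7 | 5-methoxy-3-(5-methoxy-2,2-dimethyl-3,4-dihydro-2H-chromen-6-yl)-7-(methoxymethoxy)-2H-chromen-2-one | COCOc1cc(OC)c2cc(-c3ccc4c(CCC(C)(C)O4)c3OC)c(=O)oc2c1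
F7 | step 5 | 3-[4-(dimethylamino)-2-oxobutyl]-5-methoxy-7-(methoxymethoxy)-2H-chromen-2-one | CN(C)CCC(=O)Cc1cc2c(OC)cc(OCOC)cc2oc1=O
F8 | step 5 | 3-[1-diazo-4-(dimethylamino)-2-oxobutyl]-5-methoxy-7-(methoxymethoxy)-2H-chromen-2-one | CN(C)CCC(=O)C(=[N+]=[N-])c1cc2c(OC)cc(OCOC)cc2oc1=O
F9 | step 5 | 4-diazo-4-[5-methoxy-7-(methoxymethoxy)-2-oxo-2H-chromen-3-yl]-N,N,N-trimethyl-3-oxobutan-1-aminium iodide | C[N+](C)(C)CCC(=O)C(=[N+]=[N-])c1cc2c(OC)cc(OCOC)cc2oc1=O.[I-]
F10 | step 3 | dimethyl 2-(triphenylphosphoranylidene)butanedioate | COC(=O)CC(C(=O)OC)=P(c1ccccc1)(c1ccccc1)c1ccccc1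
F11 | step 3 | dimethyl (E)-2-[2-hydroxy-6-methoxy-4-(methoxymethoxy)benzylidene]butanedioate | COC(=O)C/C(C(=O)OC)=C\c1c(O)cc(OCOC)cc1OC
F12 | step 3 | methyl [5-methoxy-7-(methoxymethoxy)-2-oxo-2H-chromen-3-yl]acetate | COC(=O)Cc1cc2c(OC)cc(OCOC)cc2oc1=O
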